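The earlier runs and the new flask stem from a simulated flask with made-up constants.

A small charge of Z, 70 µM, stands against L at 0.015 M or more, so green's L needs 214 turnovers per Z.

| setting | maple | larch | green | grey | amber | teal | ochre | red |
|---|---|---|---|---|---|---|---|---|
| L | 0.050 M | 0.050 M | 0.015 M | 0.20 M | 0.10 M | 0.030 M | 0.050 M | 0.080 M |
| D | 0.050 M | 0.075 M | 0.0750 M | 0.0750 M | 0.0750 M | 0.0750 M | 0.0750 M | 0.0750 M |
| Z | 70 µM | 35 µM | 70 µM | 70 µM | 70 µM | 70 µM | 70 µM | 70 µM |
| temperature | −20 °C | −20 °C | −20 °C | −20 °C | −20 °C | −20 °C | −20 °C | −20 °C |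
| remark | run made earlier | run made earlier |  |  |  |  |  |  |
| time |  |  | 25 min | 25 min | 25 min | 25 min | 25 min | 25 min |

| run | time / min | G / % | L / % |
|---|---|---|---|
| maple | 0.833 | 0.4 | 100.0 |
| maple | 1.50 | 1.7 | 98.0 |
| maple | 2.50 | 5.5 | 95.5 |
| maple | 3.00 | 7.7 | 91.5 |
| maple | 4.00 | 11.3 | 89.0 |
| maple | 5.00 | 15.1 | 86.4 |
| larch | 0.833 | 2.6 | 99.8 |
| larch | 1.50 | 1.3 | 98.2 |
| larch | 2.50 | 3.4 | 96.2 |
| larch | 3.00 | 0.8 | 97.5 |
| larch | 4.00 | 5.6 | 93.5 |
| larch | 5.00 | 5.6 | 94.2 |

(scatter of a reading: 1 percentage point)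

- ranking by amount of G, in percent of the L charged, from high to low, at 25 min (green / grey / amber / teal / ochre / red)
- the amount of G, in percent of the L charged of the flask you put first, at 25 min
- the amount of G, in percent of the L charged of the flask you put last, at 25 min

- given per volume of solution although it is solid: D
- at the start none of D is in solution

Maple gives the rungs of time, each read with a scatter of 1 percentage point per reading. The shortest is a lag of about 1.09 min, and at 0.833 min maple shows 0.4% of G. The next is the span of the readings: by 5.00 min G has reached 15.1%, too little for a straight line and a curve to be told apart. Read as a pseudo-first-order fall, the unconverted part shrinks at 0.0419 min⁻¹, a half-life of 16.6 min. The asked 25 min is longer, 1.51 half-lives, so the shape of the curve matters there.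

That gives the zero of the scale. If the rate is proportional to c(L) with Z and the supply of D held, the percent converted at a given time doesn't depend on the L charged, and maple's last reading, carried forward at this constant, gives the flat yield, 63.3%. A flask above it is converting a larger share of its L than the first-order case allows, and one below it a smaller share. The other end is a constant rate, which gives 0.0458 M of G, or 22.9% of grey's L. If one D goes into each G, D is grey's limiting reagent, with a ceiling of 37.5%. This reckoning puts ochre, which has maple's L and Z but more D, at the flat yield, on the assumption that the extra D changes nothing.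

The forecast gave green > teal > ochre > red > amber > grey, with 93% and 25%: “I expect percent yield to fall as L rises”. Its top stands above the flat yield and its low below it.

The flasks give green > teal > ochre > red > amber > grey, with 69.4% and 33.3%; the forecast's top is 24 points too high and its low 8.3 points too low.

E + J ⇌ X (K = 16.0 L mol⁻¹, k = 760 L mol⁻¹ s⁻¹, Ea = 38.0 kJ mol⁻¹, ΔH = −44.0 kJ mol⁻¹); Q ⇌ J (K = 0.770, k = 2.10 s⁻¹, Ea = 55.0 kJ mol⁻¹, ΔH = −9.00 kJ mol⁻¹); D ⇌ E, rate k3*(cs3 - [E]) while solid is left; crystals form when [E] > cs3 (solubility = 27.0 mM, k = 0.0110 s⁻¹); L + Z ⇌ Q (K = 8.80 L mol⁻¹, k = 1500 L mol⁻¹ s⁻¹, Ea = 36.0 kJ mol⁻¹, ΔH = 29.0 kJ mol⁻¹); X → Z + G (k = 22.0 s⁻¹, Ea = 53.0 kJ mol⁻¹); (constants at −20 °C) Ochre, at 60.7%, lies 2.6 points below the flat yield, maple taken to the asked time gives 60.3%, green lies 6.1 points above it, and grey 30 points below it. At 25.0 min grey's catalyst stood as Z 36.6%, Q 42.7%, J 19.0% and X 1.73%, with solid D at 0% and E at 0.00832 M, while green still held Z at 95.1%. Left until 1.5 h, grey holds 37.5% of G, with 0% of its D remaining.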